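**Plan**

1. Retrosynthetic cuts, in order: C8–C9 (11-membered ring, Nozaki–Hiyama–Kishi), C1–C14 (B-alkyl Suzuki), then the two cyclopentane bonds C7–C16 and C4–C5 (one [3+2] annulation onto a cyclohexenone).
2. Enabling feature: the cyclopentane (C4, C5, C6, C7, C16) is fused to the six-membered ring at C4–C16, oxygenated C3 sits next to quaternary C4, and C7 carries the sp2 carbon C8. So C3(=O)–C4(CH3)=C16 is the enone of carvone, and C5–C6–C7–C8 is a buta-2,3-dienoate.
3. Forward order: six-membered ring from (S)-carvone; cyclopentene by phosphine-catalysed [3+2] (C16–C7 first, ring closure by C4–C5); C2/C3 oxygenation; isopropenyl → C1 ketone → enol triflate → side chain; C8 ester → vinyl triflate; 11-membered ring last.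
4. Stereochemistry: C1 of carvone (bought, later excised) sets C16 and C4 in the annulation, then C2 (hydroxylation anti to C1) and C3 (hydroxyl-directed hydride). C7 comes from convex-face hydrogenation, C12 from a copper-catalysed asymmetric allylic alkylation, C9 from the macrocyclisation.

Key step: step 1

Remark: locants in names are those of the target skeleton (six-membered ring C1(=C15)–C2–C3–C4–C16; cyclopentane C4–C5–C6–C7–C16; 11-membered ring C1–C14–C13–C12–C11–C10–C9–C8–C7–C16–C15; C17 = CH3 on C15, C18 = CH3 on C4, C19 = CH2 on C8, C20 = CH2O on C12); α is the six-ring face of H-16 and CH3-18, β the face of C5 and C7.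

**Step 1**
Reactants: 1 (S)-(+)-carvone; 2 ethyl buta-2,3-dienoate
Product: 3 ethyl (3aS,5S,7aS)-7a-methyl-7-oxo-5-(prop-1-en-2-yl)-3a,4,5,6,7,7a-hexahydro-1H-indene-3-carboxylate
Conditions: PBu3 (20 mol %), toluene, 80 °C, slow addition of 2
Reagents that add atoms: none
Why: Proposed new method: PBu3 adds to the central carbon of 2 to give a phosphonium dienolate, whose α-carbon (C7) adds to C16, the β-carbon of the enone, and the C3–C4 enolate so formed attacks the terminal carbon C5 of the vinylphosphonium unit to form C4–C5, after which a proton shift and loss of PBu3 leave the C6=C7 enoate; the label applies because this annulation has not been shown on an α-alkylated endocyclic enone. The closest known reaction type is the Lu phosphine-catalysed [3+2] annulation of buta-2,3-dienoates with enones, known for acyclic and some cyclic enones and for α-methylene ketones that give α-quaternary centres. The one ring closed is the cyclopentene, by a formal 5-endo-trig attack of the enolate carbon on the P-substituted alkene (an intramolecular Michael addition to a vinylphosphonium salt). C16 is controlled by the C1 stereocentre of carvone, the nucleophile entering axially on the ring face anti to the isopropenyl group, and C4 is then fixed cis to C16 because a three-atom bridge between adjacent ring carbons can close only on the same face. The step needs α- over γ-attack of the dienolate and 1,4- over 1,2-addition; the former is the usual regiochemistry with enone acceptors, the latter follows from the soft delocalised nucleophile, and slow addition of 2 holds back allenoate oligomerisation while the unsubstituted C16 keeps the acceptor accessible.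

**Step 2**
Reactants: 3 hydrindenone ester
Product: 5 2β-hydroxy ketone (OH at C2 trans to the C1 isopropenyl group), via potassium enolate 4 (not isolated)
Conditions: KN(SiMe3)2, THF, −78 °C; then 2-(phenylsulfonyl)-3-phenyloxaziridine, −78 °C
Reagents that add atoms: 2-(phenylsulfonyl)-3-phenyloxaziridine, O=S(=O)(c1ccccc1)N1OC1c1ccccc1
Why: Davis enolate α-hydroxylation: the ketone can enolise only toward C2 because C4 is quaternary, and the oxaziridine delivers oxygen to the potassium enolate on the β face, anti to the neighbouring C1 isopropenyl group and to CH3-18, which sets C2.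

**Step 3**
Reactants: 5 2β-hydroxy ketone
Product: 6 2β,3α-diol
Conditions: Me4NBH(OAc)3, MeCN/AcOH, −20 to 0 °C
Reagents that add atoms: none
Why: Saksena–Evans hydroxyl-directed reduction: the acetoxyborohydride exchanges onto the 2β-hydroxyl and delivers hydride intramolecularly to the β face of C3, which gives the 3α-alcohol (trans-diol) and leaves the enoate and the isopropenyl group untouched.

**Step 4**
Reactants: 6 2β,3α-diol
Product: 7 2β,3α-bis(tert-butyldimethylsilyl) ether
Conditions: TBSOTf, 2,6-lutidine, CH2Cl2, 0 °C to rt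
Reagents that add atoms: tert-butyldimethylsilyl trifluoromethanesulfonate, CC(C)(C)[Si](C)(C)OS(=O)(=O)C(F)(F)F
Why: Silyl ether formation with a silyl triflate protects both hydroxyls, the neopentyl C3–OH included, against the bases, organometallic reagents and oxidants of the following steps.

**Step 5**
Reactants: 7 bis-silyl ether
Product: 10 C1 ketone (isopropenyl group replaced by C1=O), via methoxy hydroperoxide 8 (not isolated), via TEMPO alkoxyamine 9 (not isolated)
Conditions: O3, MeOH/CH2Cl2, −78 °C; then FeSO4·7H2O, TEMPO, −78 °C to rt; then mCPBA, rt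
Reagents that add atoms: TEMPO, CC1(C)CCCC(C)(C)N1[O]
Why: Oxodealkenylation: ozonolysis of the electron-rich 1,1-disubstituted alkene in methanol (the enoate reacts far more slowly), ferrous-ion reduction of the methoxy hydroperoxide, β-scission with loss of methyl acetate, TEMPO capture of the C1 radical and peracid oxidation of the alkoxyamine replace the isopropenyl control group by the C1 ketone.

**Step 6**
Reactants: 10 C1 ketone
Product: 12 15-methyl C1 ketone (C15 epimers), via lithium enolate 11 (not isolated)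
Conditions: LiN(i-Pr)2, THF, −78 °C; then MeI, DMPU, −78 to −40 °C
Reagents that add atoms: iodomethane, CI
Why: Kinetic enolate alkylation: the hindered amide base removes a proton from the C15 methylene in preference to the silyloxy-bearing C2–H and iodomethane introduces CH3-17, the configuration at C15 being irrelevant because it becomes sp2 in step 7.

**Step 7**
Reactants: 12 15-methyl C1 ketone
Product: 14 C1 enol triflate (C1(OTf)=C15(CH3)), via potassium enolate 13 (not isolated)
Conditions: KN(SiMe3)2, THF, −78 °C; then PhNTf2, −78 to 0 °C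
Reagents that add atoms: N-phenylbis(trifluoromethanesulfonimide), FC(F)(F)S(=O)(=O)N(c1ccccc1)S(=O)(=O)C(F)(F)F
Why: Enol triflate formation: deprotonation at C15–H, away from the α-silyloxy C2–H that is shielded by two silyl ethers, gives the tetrasubstituted enolate and O-sulfonylation fixes the C1=C15 double bond with CH3-17 in place.

**Step 8**
Reactants: 15 (E)-1,4-dibromobut-2-ene
Product: 16 (E)-1-bromo-4-[(4-methoxybenzyl)oxy]but-2-ene
Conditions: 4-methoxybenzyl alcohol, NaH, THF, 0 °C to rt (15 in excess)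
Reagents that add atoms: 4-methoxybenzyl alcohol, COc1ccc(CO)cc1
Why: Williamson ether synthesis by SN2 displacement of one allylic bromide, the excess of symmetrical dibromide holding back double substitution.

**Step 9**
Reactants: 16 allylic bromide; 17 2-(2-bromoethyl)-1,3-dioxolane
Product: 19 (S)-2-[3-{[(4-methoxybenzyl)oxy]methyl}pent-4-en-1-yl]-1,3-dioxolane, via Grignard reagent 18 (not isolated)
Conditions: Mg, THF, 25 °C; then CuBr·SMe2 (3 mol %), Taniaphos (3.3 mol %, the enantiomer that gives the S product), CH2Cl2, −78 °C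
Reagents that add atoms: none
Why: Copper-catalysed asymmetric allylic alkylation: the Grignard reagent attacks the allylic bromide in SN2′ fashion to give the branched terminal alkene, and the chiral ferrocenyl diphosphine on copper controls the face of attack and thus C12 (catalyst control).

**Step 10**
Reactants: 19 alkene fragment; 14 C1 enol triflate
Product: 21 C1-alkylated hydrindene ester (C14–C9 chain on C1; C9 as dioxolane; C20 as PMB ether), via alkylborane 20 (not isolated)
Conditions: 9-BBN dimer, THF, rt; then 14, Pd(dppf)Cl2 (10 mol %), AsPh3, Cs2CO3, DMF/H2O, rt to 50 °C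
Reagents that add atoms: none
Why: B-alkyl Suzuki–Miyaura coupling: anti-Markovnikov hydroboration of the terminal alkene and palladium-catalysed sp3–sp2 coupling with the enol triflate form C1–C14 and complete the tetrasubstituted C1=C15 alkene.

**Step 11**
Reactants: 21 ethyl ester
Product: 23 methyl enone (C6=C7–C8(=O)CH3), via Weinreb amide 22 (not isolated)
Conditions: MeNH(OMe)·HCl, i-PrMgCl, THF, −20 °C; then MeMgBr, 0 °C
Reagents that add atoms: methylmagnesium bromide, C[Mg]Br
Why: Weinreb ketone synthesis in one pot: the magnesium amide converts the ester into the N-methoxy-N-methylamide, whose chelated tetrahedral adduct with MeMgBr collapses to the methyl ketone only on work-up, so that neither over-addition nor conjugate addition intervenes.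

**Step 12**
Reactants: 23 methyl enone
Product: 24 (7R)-methyl ketone (7α-H; acetyl group on the concave β face)
Conditions: H2 (1 atm), Pd/C, pyridine (trace), EtOAc, rt
Reagents that add atoms: none
Why: Heterogeneous catalytic hydrogenation of the enone C=C: hydrogen adds syn from the convex α face of the cis-fused hydrindene (the face of H-16 and CH3-18), which puts the acetyl group on the concave face and sets C7, while pyridine suppresses hydrogenolysis of the PMB ether and the tetrasubstituted C1=C15 alkene does not react.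

**Step 13**
Reactants: 24 methyl ketone
Product: 26 vinyl triflate (C8(OTf)=C19H2), via potassium enolate 25 (not isolated)
Conditions: KN(SiMe3)2, THF, −78 °C; then PhNTf2, −78 °C
Reagents that add atoms: N-phenylbis(trifluoromethanesulfonimide), FC(F)(F)S(=O)(=O)N(c1ccccc1)S(=O)(=O)C(F)(F)F
Why: Kinetic enol triflate formation: the bulky amide base deprotonates the methyl group and not the hindered C7–H, so that O-sulfonylation gives the 2-triflyloxy-1-alkene (C8=C19) and locks the C7 configuration before it can epimerise.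

**Step 14**
Reactants: 26 vinyl triflate
Product: 27 C9 aldehyde
Conditions: PPTS, acetone/H2O, 60 °C
Reagents that add atoms: water, O
Why: Acid-catalysed acetal exchange with acetone (acetal hydrolysis) frees the C9 aldehyde under conditions that the secondary TBS ethers, the PMB ether and the vinyl triflate survive.

**Step 15**
Reactants: 27 aldehyde vinyl triflate
Product: 28 macrocyclic (9S)-allylic alcohol
Conditions: CrCl2 (excess), NiCl2 (cat.), DMSO/THF, rt, high dilution
Reagents that add atoms: none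
Why: Nozaki–Hiyama–Kishi reaction: nickel-catalysed conversion of the vinyl triflate into an alkenylchromium species and its intramolecular 1,2-addition to the aldehyde close the 11-membered ring by the C8–C9 bond under high dilution, C9 being set under substrate control by the conformation of the closing ring with attack on the aldehyde face turned away from the hydrindane expected to give the 9S alcohol.

**Step 16**
Reactants: 28 macrocyclic alcohol
Product: 29 9,20-diol
Conditions: DDQ, CH2Cl2/pH 7 buffer, 0 °C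
Reagents that add atoms: none
Why: Oxidative PMB ether cleavage: DDQ abstracts hydride from the electron-rich benzylic position and hydrolysis of the oxocarbenium ion frees the C20 hydroxyl without touching silyl ethers or alkenes.

**Step 17**
Reactants: 29 9,20-diol
Product: 30 9,20-diacetate
Conditions: Ac2O, pyridine, DMAP (cat.), CH2Cl2, 0 °C to rt
Reagents that add atoms: acetic anhydride, CC(=O)OC(C)=O
Why: Acylation under DMAP catalysis esterifies the only two free hydroxyls, at C9 and C20, the C2 and C3 oxygens being silylated.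

**Step 18**
Reactants: 30 bis-silyl diacetate
Product: 31 CNP0193272.1
Conditions: HF·pyridine, pyridine/THF, 0 °C to rt
Reagents that add atoms: none
Why: Fluoride-mediated desilylation: the Si–F bond strength drives cleavage of both TBS ethers under buffered conditions that leave the two acetates, the allylic C9–O bond and the alkenes intact.

**Compound list**

1 | (S)-(+)-carvone, (5S)-2-methyl-5-(prop-1-en-2-yl)cyclohex-2-en-1-one | CC(=C)[C@H]1CC=C(C)C(=O)C1 | starting material
2 | ethyl buta-2,3-dienoate | C=C=CC(=O)OCC | starting material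
3 | ethyl (3aS,5S,7aS)-7a-methyl-7-oxo-5-(prop-1-en-2-yl)-3a,4,5,6,7,7a-hexahydro-1H-indene-3-carboxylate (cis-fused; isopropenyl α on C1; ester carbon = C8) | CC(=C)[C@H]1C[C@@H]2C(C(=O)OCC)=CC[C@]2(C)C(=O)C1 | intermediate
4 | potassium enolate of 3 (C2=C3–OK) | CC(=C)[C@H]1C[C@@H]2C(C(=O)OCC)=CC[C@]2(C)C([O-])=C1.[K+] | intermediate
5 | 2β-hydroxy derivative of 3 (C3 ketone) | CC(=C)[C@H]1C[C@@H]2C(C(=O)OCC)=CC[C@]2(C)C(=O)[C@@H]1O | intermediate
6 | 2β,3α-diol (trans) | CC(=C)[C@H]1C[C@@H]2C(C(=O)OCC)=CC[C@]2(C)[C@@H](O)[C@@H]1O | intermediate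
7 | 2β,3α-bis(tert-butyldimethylsilyl) ether of 6 | CC(=C)[C@H]1C[C@@H]2C(C(=O)OCC)=CC[C@]2(C)[C@@H](O[Si](C)(C)C(C)(C)C)[C@@H]1O[Si](C)(C)C(C)(C)C | intermediate
8 | methoxy hydroperoxide: 7 with C(CH3)(OCH3)OOH on C1 | COC(C)(OO)[C@H]1C[C@@H]2C(C(=O)OCC)=CC[C@]2(C)[C@@H](O[Si](C)(C)C(C)(C)C)[C@@H]1O[Si](C)(C)C(C)(C)C | intermediate
9 | TEMPO alkoxyamine: 7 with O-(2,2,6,6-tetramethylpiperidin-1-yl) on C1 (C1 epimers) | CC1(C)CCCC(C)(C)N1OC1C[C@@H]2C(C(=O)OCC)=CC[C@]2(C)[C@@H](O[Si](C)(C)C(C)(C)C)[C@@H]1O[Si](C)(C)C(C)(C)C | intermediate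
10 | C1 ketone | O=C1C[C@@H]2C(C(=O)OCC)=CC[C@]2(C)[C@@H](O[Si](C)(C)C(C)(C)C)[C@@H]1O[Si](C)(C)C(C)(C)C | intermediate
11 | lithium enolate of 10 (C1(OLi)=C15) | [Li+].[O-]C1=C[C@@H]2C(C(=O)OCC)=CC[C@]2(C)[C@@H](O[Si](C)(C)C(C)(C)C)[C@@H]1O[Si](C)(C)C(C)(C)C | intermediate
12 | 15-methyl C1 ketone (C15 epimers) | O=C1C(C)[C@@H]2C(C(=O)OCC)=CC[C@]2(C)[C@@H](O[Si](C)(C)C(C)(C)C)[C@@H]1O[Si](C)(C)C(C)(C)C | intermediate
13 | potassium enolate of 12 (C1(OK)=C15(CH3)) | [K+].[O-]C1=C(C)[C@@H]2C(C(=O)OCC)=CC[C@]2(C)[C@@H](O[Si](C)(C)C(C)(C)C)[C@@H]1O[Si](C)(C)C(C)(C)C | intermediate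
14 | C1 enol triflate (C1(OTf)=C15(CH3)) | O=S(=O)(OC1=C(C)[C@@H]2C(C(=O)OCC)=CC[C@]2(C)[C@@H](O[Si](C)(C)C(C)(C)C)[C@@H]1O[Si](C)(C)C(C)(C)C)C(F)(F)F | intermediate
15 | (E)-1,4-dibromobut-2-ene | BrC/C=C/CBr | starting material
16 | (E)-1-bromo-4-[(4-methoxybenzyl)oxy]but-2-ene | BrC/C=C/COCc1ccc(OC)cc1 | intermediate
17 | 2-(2-bromoethyl)-1,3-dioxolane | BrCCC1OCCO1 | starting material
18 | [2-(1,3-dioxolan-2-yl)ethyl]magnesium bromide | Br[Mg]CCC1OCCO1 | intermediate
19 | (S)-2-[3-{[(4-methoxybenzyl)oxy]methyl}pent-4-en-1-yl]-1,3-dioxolane (C9–C14 and C20) | C=C[C@@H](COCc1ccc(OC)cc1)CCC1OCCO1 | intermediate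
20 | B-alkyl-9-borabicyclo[3.3.1]nonane from 19 (boron on C14) | B1(CC[C@@H](COCc2ccc(OC)cc2)CCC2OCCO2)C2CCCC1CCC2 | intermediate
21 | Suzuki product: ethyl ester with the C14–C9 chain on C1, C9 as 1,3-dioxolane, C20 as PMB ether, 2β,3α-bis-TBS | C1(OCCO1)CC[C@H](COCc1ccc(OC)cc1)CCC1=C(C)[C@@H]2C(C(=O)OCC)=CC[C@]2(C)[C@@H](O[Si](C)(C)C(C)(C)C)[C@@H]1O[Si](C)(C)C(C)(C)C | intermediate
22 | N-methoxy-N-methylamide of 21 | C1(OCCO1)CC[C@H](COCc1ccc(OC)cc1)CCC1=C(C)[C@@H]2C(C(=O)N(C)OC)=CC[C@]2(C)[C@@H](O[Si](C)(C)C(C)(C)C)[C@@H]1O[Si](C)(C)C(C)(C)C | intermediate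
23 | methyl enone (C6=C7–C8(=O)CH3) | C1(OCCO1)CC[C@H](COCc1ccc(OC)cc1)CCC1=C(C)[C@@H]2C(C(C)=O)=CC[C@]2(C)[C@@H](O[Si](C)(C)C(C)(C)C)[C@@H]1O[Si](C)(C)C(C)(C)C | intermediate
24 | (7R)-methyl ketone (7α-H) | C1(OCCO1)CC[C@H](COCc1ccc(OC)cc1)CCC1=C(C)[C@@H]2[C@H](C(C)=O)CC[C@]2(C)[C@@H](O[Si](C)(C)C(C)(C)C)[C@@H]1O[Si](C)(C)C(C)(C)C | intermediate
25 | potassium enolate of 24 (C8(OK)=C19H2) | [K+].C1(OCCO1)CC[C@H](COCc1ccc(OC)cc1)CCC1=C(C)[C@@H]2[C@H](C(=C)[O-])CC[C@]2(C)[C@@H](O[Si](C)(C)C(C)(C)C)[C@@H]1O[Si](C)(C)C(C)(C)C | intermediate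
26 | vinyl triflate (C8(OTf)=C19H2) | C1(OCCO1)CC[C@H](COCc1ccc(OC)cc1)CCC1=C(C)[C@@H]2[C@H](C(=C)OS(=O)(=O)C(F)(F)F)CC[C@]2(C)[C@@H](O[Si](C)(C)C(C)(C)C)[C@@H]1O[Si](C)(C)C(C)(C)C | intermediate
27 | C9 aldehyde of 26 | O=CCC[C@H](COCc1ccc(OC)cc1)CCC1=C(C)[C@@H]2[C@H](C(=C)OS(=O)(=O)C(F)(F)F)CC[C@]2(C)[C@@H](O[Si](C)(C)C(C)(C)C)[C@@H]1O[Si](C)(C)C(C)(C)C | intermediate
28 | macrocyclic (9S)-allylic alcohol (20-O-PMB, 2,3-bis-O-TBS) | C=C1[C@@H](O)CC[C@H](COCc4ccc(OC)cc4)CCC2=C(C)[C@@H]3[C@H]1CC[C@]3(C)[C@@H](O[Si](C)(C)C(C)(C)C)[C@@H]2O[Si](C)(C)C(C)(C)C | intermediate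
29 | 9,20-diol (2,3-bis-O-TBS) | C=C1[C@@H](O)CC[C@H](CO)CCC2=C(C)[C@@H]3[C@H]1CC[C@]3(C)[C@@H](O[Si](C)(C)C(C)(C)C)[C@@H]2O[Si](C)(C)C(C)(C)C | intermediate
30 | 9,20-diacetate (2,3-bis-O-TBS) | C=C1[C@@H](OC(C)=O)CC[C@H](COC(C)=O)CCC2=C(C)[C@@H]3[C@H]1CC[C@]3(C)[C@@H](O[Si](C)(C)C(C)(C)C)[C@@H]2O[Si](C)(C)C(C)(C)C | intermediate
31 | CNP0193272.1, the (2R,3R,4S,7R,9S,12R,16S)-2β,3α-diol 9,20-diacetate | C=C1[C@@H](OC(C)=O)CC[C@H](COC(C)=O)CCC2=C(C)[C@@H]3[C@H]1CC[C@]3(C)[C@@H](O)[C@@H]2O | target

**Step count and risks**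

Total steps: 18. Longest linear sequence: 16 (steps 1–7 and 10–18, from (S)-carvone); steps 8 and 9 make the side-chain fragment.

Steps most likely to fail:

Step 1 (Proposed new method). The phosphonium dienolate may consume the allenoate by self-oligomerisation faster than it adds to the α-methylated enone, or it may add through its γ-carbon. The fallback uses known chemistry and keeps the same ring-closing bond. It sets out from 1. Michael addition of triethyl phosphonoacetate (NaOEt, EtOH), anti to the isopropenyl group, gives the phosphonate adduct F1. Horner–Wadsworth–Emmons olefination of F1 with chloroacetaldehyde (LiCl, DBU, MeCN) gives the (E)-γ-chloro enoate F2, in which the CH2Cl group lies cis to the ring. KOt-Bu in THF then forms the C3–C4 enolate, which displaces the allylic chloride (5-exo-tet, C4–C5) and closes the cis-fused cyclopentene, coming back to the route at 3.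

Step 15. Attack on the wrong face of the aldehyde during ring closure would give mainly the 9R alcohol. The fallback sets out from 27 again. The 9-epimeric alcohol F3 formed in the Nozaki–Hiyama–Kishi reaction is oxidised with Dess–Martin periodinane to the macrocyclic α-methylene ketone F4. F4 is reduced under reagent control with BH3·SMe2 and (R)-2-methyl-CBS-oxazaborolidine (C8 taken as the large group), coming back to the route at 28.

Step 12. Delivery of hydrogen to the concave face of C6=C7, or to both faces, would place the acetyl group on the convex face. The fallback sets out from 23. Reduction with BH3·SMe2 and (R)-2-methyl-CBS-oxazaborolidine gives the (8S)-allylic alcohol F5. Hydroxyl-directed hydrogenation with [Ir(cod)(PCy3)(py)]PF6 (H2, CH2Cl2) adds hydrogen to the face on which the hydroxyl lies in the conformer that turns H-8 toward C16 (allylic 1,2-strain), which is the α face, and gives the saturated alcohol F6. Dess–Martin oxidation comes back to the route at 24.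

**Further compounds**

F1 | step 1 | ethyl 2-(diethoxyphosphoryl)-2-[2-methyl-3-oxo-5-(prop-1-en-2-yl)cyclohexyl]acetate (side chain on C16 trans to isopropenyl; epimers at C4 and C7) | CC(=C)[C@H]1C[C@H](C(C(=O)OCC)P(=O)(OCC)OCC)C(C)C(=O)C1
F2 | step 1 | ethyl (E)-4-chloro-2-[2-methyl-3-oxo-5-(prop-1-en-2-yl)cyclohexyl]but-2-enoate (epimers at C4) | CC(=C)[C@H]1C[C@H](/C(C(=O)OCC)=C\CCl)C(C)C(=O)C1
F3 | step 15 | 9R epimer of 28 | C=C1[C@H](O)CC[C@H](COCc4ccc(OC)cc4)CCC2=C(C)[C@@H]3[C@H]1CC[C@]3(C)[C@@H](O[Si](C)(C)C(C)(C)C)[C@@H]2O[Si](C)(C)C(C)(C)C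
F4 | step 15 | macrocyclic α-methylene ketone (C9 ketone of 28) | C=C1C(=O)CC[C@H](COCc4ccc(OC)cc4)CCC2=C(C)[C@@H]3[C@H]1CC[C@]3(C)[C@@H](O[Si](C)(C)C(C)(C)C)[C@@H]2O[Si](C)(C)C(C)(C)C
F5 | step 12 | (8S)-allylic alcohol from 23 (C6=C7–C8H(OH)CH3) | C1(OCCO1)CC[C@H](COCc1ccc(OC)cc1)CCC1=C(C)[C@@H]2C([C@H](C)O)=CC[C@]2(C)[C@@H](O[Si](C)(C)C(C)(C)C)[C@@H]1O[Si](C)(C)C(C)(C)C
F6 | step 12 | (7R,8S)-saturated alcohol | C1(OCCO1)CC[C@H](COCc1ccc(OC)cc1)CCC1=C(C)[C@@H]2[C@H]([C@H](C)O)CC[C@]2(C)[C@@H](O[Si](C)(C)C(C)(C)C)[C@@H]1O[Si](C)(C)C(C)(C)C
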